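**Retrosynthetic overview**

1. Both anhydride rings close together in the last step from a tetraester; the same acid treatment frees the CH2OH (tert-butyl ether) and the ketone (dioxolane).
2. Each ring is carried as a (Z)-maleate diester, made from a β-keto ester by chelation-controlled (Z)-enol triflation and Pd-catalysed methoxycarbonylation; the ring A maleate is made first, the ring B maleate second.
3. Key disconnection: the C3–C4 bond of ring B, formed by intermolecular aldol addition of the lithium enolate of a ketal-masked methyl 4-oxooctanoate (fragment 2) to the α-branched aldehyde that already carries ring A (fragment 1), then oxidation.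
4. Ring A carbons: crossed Claisen acylation of the side-arm tert-butyl ester enolate with a tert-butoxyacetyl Weinreb amide.
5. The single stereocentre: oxazolidinone-controlled Michael addition of an N-heptanoyl imide titanium enolate to tert-butyl acrylate.

Assumption: the target is the (R)-enantiomer as drawn, with the free hydroxymethyl anhydride in ring A; the route has not been run, so conditions are proposed from standard practice.

**Route**

Step 1
Reactants: 1 methyl 4-chloro-4-oxobutanoate; 2 butylmagnesium chloride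
Product: 3 methyl 4-oxooctanoate
Conditions: Fe(acac)3 (3 mol %), THF, −78 °C, 15 min
Reagents that add atoms: none
Why: Fe(acac)3-catalysed acylation of the Grignard reagent by the acid chloride is far faster at −78 °C than addition to the methyl ester or to the product ketone.

Step 2
Reactants: 3 methyl 4-oxooctanoate
Product: 4 methyl 3-(2-butyl-1,3-dioxolan-2-yl)propanoate
Conditions: HOCH2CH2OH (3 equiv), p-TsOH·H2O (cat.), toluene, reflux, Dean–Stark
Reagents that add atoms: ethylene glycol, OCCO
Why: acid-catalysed ketalisation with azeotropic removal of water masks the ketone as a base-stable dioxolane, so the ester can later be enolised.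

Step 3
Reactants: 5 tert-butoxyacetic acid
Product: 7 2-tert-butoxy-N-methoxy-N-methylacetamide, via acyl imidazole 6 (not isolated)
Conditions: CDI, CH2Cl2, rt, 1 h; then MeNHOMe·HCl, rt, 12 h
Reagents that add atoms: N,O-dimethylhydroxylamine hydrochloride, CNOC.Cl
Why: CDI activation followed by aminolysis of the acyl imidazole is the standard Weinreb amide synthesis.

Step 4
Reactants: 8 (4S)-4-benzyl-1,3-oxazolidin-2-one; 9 heptanoyl chloride
Product: 11 (4S)-4-benzyl-3-heptanoyl-1,3-oxazolidin-2-one, via lithium oxazolidinide 10 (not isolated)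
Conditions: n-BuLi, THF, −78 °C; then 9, −78 → 0 °C
Reagents that add atoms: none
Why: N-acylation of the lithiated Evans auxiliary by the acid chloride is quantitative and leaves the auxiliary stereocentre untouched.

Step 5
Reactants: 11 (4S)-4-benzyl-3-heptanoyl-1,3-oxazolidin-2-one; 12 tert-butyl acrylate
Product: 14 tert-butyl (4R)-4-{[(4S)-4-benzyl-2-oxo-1,3-oxazolidin-3-yl]carbonyl}nonanoate, via chlorotitanium Z-enolate 13 (not isolated)
Conditions: TiCl4/Ti(OiPr)4 (3:1, gives TiCl3(OiPr), 1.05 equiv), iPr2NEt (1.1 equiv), CH2Cl2, 0 °C, 1 h; then 12 (1.5 equiv), 0 °C, 6 h; aq NH4Cl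
Reagents that add atoms: none
Why: in this Evans asymmetric Michael addition the chelated Z-titanium enolate is attacked by the acrylate on the face opposite the benzyl group, which sets the only stereocentre as R (the minor diastereomer is removed by chromatography).

Step 6
Reactants: 14 tert-butyl (4R)-4-{[(4S)-4-benzyl-2-oxo-1,3-oxazolidin-3-yl]carbonyl}nonanoate
Product: 15 tert-butyl (4R)-4-(hydroxymethyl)nonanoate
Conditions: LiBH4 (1.2 equiv), H2O (1.2 equiv), Et2O, 0 °C, 1 h; aq NaOH
Reagents that add atoms: none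
Why: LiBH4 reduces the activated exocyclic imide carbonyl to the primary alcohol and releases the auxiliary, while the tert-butyl ester neither reduces nor lactonises at 0 °C.

Step 7
Reactants: 15 tert-butyl (4R)-4-(hydroxymethyl)nonanoate
Product: 16 tert-butyl (4R)-4-{[(tert-butyldimethylsilyl)oxy]methyl}nonanoate
Conditions: TBSCl, imidazole, DMF, rt
Reagents that add atoms: tert-butyldimethylsilyl chloride, CC(C)(C)[Si](C)(C)Cl
Why: standard silylation of the primary alcohol, giving an ether that survives the strong-base, triflation and carbonylation steps.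

Step 8
Reactants: 16 tert-butyl (4R)-4-{[(tert-butyldimethylsilyl)oxy]methyl}nonanoate; 7 2-tert-butoxy-N-methoxy-N-methylacetamide
Product: 18 tert-butyl (4R)-2-(tert-butoxyacetyl)-4-{[(tert-butyldimethylsilyl)oxy]methyl}nonanoate (both C2 epimers), via lithium enolate 17 (not isolated)
Conditions: LiN(iPr)2 (1.1 equiv), THF, −78 °C, 45 min; then 7 (1.4 equiv), −78 → −20 °C; aq NH4Cl
Reagents that add atoms: none
Why: in this crossed Claisen acylation the chelated tetrahedral adduct of the Weinreb amide persists until quench, so one equivalent of the non-self-condensing tert-butyl ester enolate suffices.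

Step 9
Reactants: 18 tert-butyl (4R)-2-(tert-butoxyacetyl)-4-{[(tert-butyldimethylsilyl)oxy]methyl}nonanoate
Product: 20 tert-butyl (2Z,4R)-2-[2-tert-butoxy-1-(trifluoromethanesulfonyloxy)ethylidene]-4-{[(tert-butyldimethylsilyl)oxy]methyl}nonanoate (OTf cis to CO2tBu), via sodium Z-enolate 19 (not isolated)
Conditions: NaH (1.2 equiv), CH2Cl2, 0 °C, 30 min; then Tf2O (1.2 equiv), −78 → 0 °C
Reagents that add atoms: trifluoromethanesulfonic anhydride, O=S(=O)(OS(=O)(=O)C(F)(F)F)C(F)(F)F
Why: the sodium enolate is held in the chelated Z form (Na+ bridging enolate oxygen and ester carbonyl), so O-sulfonylation gives the Z-enol triflate with OTf cis to the ester, the geometry a maleate needs.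

Step 10
Reactants: 20 the (Z)-enol triflate from step 9
Product: 21 1-tert-butyl 4-methyl (2Z)-3-(tert-butoxymethyl)-2-[(2R)-2-{[(tert-butyldimethylsilyl)oxy]methyl}heptyl]but-2-enedioate
Conditions: Pd(OAc)2 (10 mol %), dppf (12 mol %), CO (1 atm), MeOH (30 equiv), Et3N (2 equiv), DMF, 60 °C
Reagents that add atoms: carbon monoxide, [C-]#[O+]; methanol, CO
Why: in this palladium-catalysed alkoxycarbonylation, zerovalent palladium (formed in situ) adds to the vinyl C–OTf bond, inserts CO and is methanolysed with retention of alkene geometry, so the two esters end up cis.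

Step 11
Reactants: 21 the silyl-protected ring A maleate
Product: 22 1-tert-butyl 4-methyl (2Z)-3-(tert-butoxymethyl)-2-[(2R)-2-(hydroxymethyl)heptyl]but-2-enedioate
Conditions: HF·pyridine, pyridine, THF, 0 °C → rt
Reagents that add atoms: none
Why: buffered fluoride desilylation frees the primary alcohol without touching the tert-butyl ester, tert-butyl ether or maleate.

Step 12
Reactants: 22 the primary alcohol
Product: 23 1-tert-butyl 4-methyl (2Z)-3-(tert-butoxymethyl)-2-[(2R)-2-formylheptyl]but-2-enedioate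
Conditions: Dess–Martin periodinane (1.3 equiv), NaHCO3, CH2Cl2, 0 °C → rt; used at once
Reagents that add atoms: none
Why: buffered Dess–Martin oxidation gives the α-branched aldehyde under neutral conditions that do not epimerise the stereocentre.

Step 13
Reactants: 23 the aldehyde (fragment 1); 4 methyl 3-(2-butyl-1,3-dioxolan-2-yl)propanoate (fragment 2)
Product: 25 1-tert-butyl 4-methyl (2Z)-3-(tert-butoxymethyl)-2-[(2R)-2-{2-[(2-butyl-1,3-dioxolan-2-yl)methyl]-1-hydroxy-3-methoxy-3-oxopropyl}heptyl]but-2-enedioate (diastereomer mixture at the two new carbons), via lithium enolate 24 (not isolated)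
Conditions: 4 (1.6 equiv), LiN(iPr)2 (1.5 equiv), THF, −78 °C, 40 min; then 23, −78 °C, 20 min; aq NH4Cl at −78 °C
Reagents that add atoms: none
Why: aldol addition of an ester lithium enolate to an aldehyde is much faster at −78 °C than attack on the hindered maleate esters, and it joins the two fragments; the two new stereocentres are removed in steps 14–15.

Step 14
Reactants: 25 the β-hydroxy ester
Product: 26 1-tert-butyl 4-methyl (2Z)-3-(tert-butoxymethyl)-2-[(2R)-2-{2-[(2-butyl-1,3-dioxolan-2-yl)methyl]-3-methoxy-3-oxopropanoyl}heptyl]but-2-enedioate (both epimers at the carbon between the carbonyls)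
Conditions: Dess–Martin periodinane (1.5 equiv), NaHCO3, CH2Cl2, rt
Reagents that add atoms: none
Why: Dess–Martin oxidation of the secondary alcohol gives the β-keto ester, which enolises only between the two carbonyls, so the adjacent stereocentre is not scrambled.

Step 15
Reactants: 26 the β-keto ester
Product: 28 1-tert-butyl 4-methyl (2Z)-3-(tert-butoxymethyl)-2-[(2R)-2-{(1Z)-2-[(2-butyl-1,3-dioxolan-2-yl)methyl]-3-methoxy-3-oxo-1-(trifluoromethanesulfonyloxy)prop-1-en-1-yl}heptyl]but-2-enedioate (OTf cis to CO2Me), via sodium Z-enolate 27 (not isolated)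
Conditions: NaH (1.15 equiv), CH2Cl2, 0 °C, 30 min; then Tf2O (1.15 equiv), −78 → 0 °C
Reagents that add atoms: trifluoromethanesulfonic anhydride, O=S(=O)(OS(=O)(=O)C(F)(F)F)C(F)(F)F
Why: NaH removes only the proton between the two carbonyls, and triflation of the chelated Z-enolate fixes OTf cis to the ester as in step 9.

Step 16
Reactants: 28 the (Z)-enol triflate of ring B
Product: 29 dimethyl (2Z)-2-[(2-butyl-1,3-dioxolan-2-yl)methyl]-3-{(2R)-1-[(2Z)-1-tert-butoxy-3-(tert-butoxymethyl)-4-methoxy-1,4-dioxobut-2-en-2-yl]heptan-2-yl}but-2-enedioate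
Conditions: Pd(OAc)2 (10 mol %), dppf (12 mol %), CO (1 atm), MeOH (30 equiv), Et3N (2 equiv), DMF, 65 °C
Reagents that add atoms: carbon monoxide, [C-]#[O+]; methanol, CO
Why: palladium-catalysed alkoxycarbonylation with retention of geometry, as in step 10, completes the second (Z)-maleate.

Step 17
Reactants: 29 the tetraester
Product: 31 3-{(2R)-1-[4-(hydroxymethyl)-2,5-dioxo-2,5-dihydrofuran-3-yl]heptan-2-yl}-4-(2-oxohexyl)furan-2,5-dione (the target), via trilithium tricarboxylate 30 (not isolated)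
Conditions: LiOH·H2O (10 equiv), THF/MeOH/H2O (2:1:1), rt → 40 °C; evaporate; then TFA/H2O (95:5), 0 °C → rt, 3 h; evaporate from toluene; THF/H2O, rt, 30 min
Reagents that add atoms: lithium hydroxide, [Li+].[OH-]; water, O
Why: saponification of the three methyl esters, then acidolysis of the tert-butyl ester, tert-butyl ether and dioxolane, gives two dialkylmaleic acids that close spontaneously to the anhydrides; the CH2OH stays free because it is trans to the carboxyl it could otherwise lactonise with.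

**Compound list**

1 | methyl 4-chloro-4-oxobutanoate | COC(=O)CCC(=O)Cl | starting material
2 | butylmagnesium chloride | CCCC[Mg]Cl | starting material
3 | methyl 4-oxooctanoate | CCCCC(=O)CCC(=O)OC | intermediate
4 | methyl 3-(2-butyl-1,3-dioxolan-2-yl)propanoate | CCCCC1(CCC(=O)OC)OCCO1 | intermediate
5 | tert-butoxyacetic acid | CC(C)(C)OCC(=O)O | starting material
6 | 2-tert-butoxy-1-(1H-imidazol-1-yl)ethan-1-one | CC(C)(C)OCC(=O)n1ccnc1 | intermediate
7 | 2-tert-butoxy-N-methoxy-N-methylacetamide | CC(C)(C)OCC(=O)N(C)OC | intermediate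
8 | (4S)-4-benzyl-1,3-oxazolidin-2-one | O=C1N[C@@H](Cc2ccccc2)CO1 | starting material
9 | heptanoyl chloride | CCCCCCC(=O)Cl | starting material
10 | lithium (4S)-4-benzyl-2-oxo-1,3-oxazolidin-3-ide | [Li]N1[C@@H](Cc2ccccc2)COC1=O | intermediate
11 | (4S)-4-benzyl-3-heptanoyl-1,3-oxazolidin-2-one | CCCCCCC(=O)N1[C@@H](Cc2ccccc2)COC1=O | intermediate
12 | tert-butyl acrylate | C=CC(=O)OC(C)(C)C | starting material
13 | dichloro(isopropoxy)titanium Z-enolate of 11 | CCCCC/C=C(\O[Ti](Cl)(Cl)OC(C)C)N1[C@@H](Cc2ccccc2)COC1=O | intermediate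
14 | tert-butyl (4R)-4-{[(4S)-4-benzyl-2-oxo-1,3-oxazolidin-3-yl]carbonyl}nonanoate | CCCCC[C@H](CCC(=O)OC(C)(C)C)C(=O)N1[C@@H](Cc2ccccc2)COC1=O | intermediate
15 | tert-butyl (4R)-4-(hydroxymethyl)nonanoate | CCCCC[C@H](CCC(=O)OC(C)(C)C)CO | intermediate
16 | tert-butyl (4R)-4-{[(tert-butyldimethylsilyl)oxy]methyl}nonanoate | CCCCC[C@H](CCC(=O)OC(C)(C)C)CO[Si](C)(C)C(C)(C)C | intermediate
17 | lithium enolate of 16 | CCCCC[C@H](CC=C(O[Li])OC(C)(C)C)CO[Si](C)(C)C(C)(C)C | intermediate
18 | tert-butyl (4R)-2-(tert-butoxyacetyl)-4-{[(tert-butyldimethylsilyl)oxy]methyl}nonanoate (both C2 epimers) | CCCCC[C@H](CC(C(=O)OC(C)(C)C)C(=O)COC(C)(C)C)CO[Si](C)(C)C(C)(C)C | intermediate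
19 | sodium Z-enolate of 18 (O–Na cis to CO2tBu) | CCCCC[C@H](C/C(C(=O)OC(C)(C)C)=C(/O[Na])COC(C)(C)C)CO[Si](C)(C)C(C)(C)C | intermediate
20 | tert-butyl (2Z,4R)-2-[2-tert-butoxy-1-(trifluoromethanesulfonyloxy)ethylidene]-4-{[(tert-butyldimethylsilyl)oxy]methyl}nonanoate | CCCCC[C@H](C/C(C(=O)OC(C)(C)C)=C(/OS(=O)(=O)C(F)(F)F)COC(C)(C)C)CO[Si](C)(C)C(C)(C)C | intermediate
21 | 1-tert-butyl 4-methyl (2Z)-3-(tert-butoxymethyl)-2-[(2R)-2-{[(tert-butyldimethylsilyl)oxy]methyl}heptyl]but-2-enedioate | CCCCC[C@H](C/C(C(=O)OC(C)(C)C)=C(/C(=O)OC)COC(C)(C)C)CO[Si](C)(C)C(C)(C)C | intermediate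
22 | 1-tert-butyl 4-methyl (2Z)-3-(tert-butoxymethyl)-2-[(2R)-2-(hydroxymethyl)heptyl]but-2-enedioate | CCCCC[C@H](C/C(C(=O)OC(C)(C)C)=C(/C(=O)OC)COC(C)(C)C)CO | intermediate
23 | 1-tert-butyl 4-methyl (2Z)-3-(tert-butoxymethyl)-2-[(2R)-2-formylheptyl]but-2-enedioate | CCCCC[C@H](C/C(C(=O)OC(C)(C)C)=C(/C(=O)OC)COC(C)(C)C)C=O | intermediate
24 | lithium enolate of 4 | CCCCC1(CC=C(O[Li])OC)OCCO1 | intermediate
25 | 1-tert-butyl 4-methyl (2Z)-3-(tert-butoxymethyl)-2-[(2R)-2-{2-[(2-butyl-1,3-dioxolan-2-yl)methyl]-1-hydroxy-3-methoxy-3-oxopropyl}heptyl]but-2-enedioate (diastereomer mixture at the carbinol carbon and the adjacent ester carbon) | CCCCC[C@H](C/C(C(=O)OC(C)(C)C)=C(/C(=O)OC)COC(C)(C)C)C(O)C(CC1(CCCC)OCCO1)C(=O)OC | intermediate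
26 | 1-tert-butyl 4-methyl (2Z)-3-(tert-butoxymethyl)-2-[(2R)-2-{2-[(2-butyl-1,3-dioxolan-2-yl)methyl]-3-methoxy-3-oxopropanoyl}heptyl]but-2-enedioate (both epimers at the carbon between the carbonyls) | CCCCC[C@H](C/C(C(=O)OC(C)(C)C)=C(/C(=O)OC)COC(C)(C)C)C(=O)C(CC1(CCCC)OCCO1)C(=O)OC | intermediate
27 | sodium Z-enolate of 26 (O–Na cis to CO2Me) | CCCCC[C@H](C/C(C(=O)OC(C)(C)C)=C(/C(=O)OC)COC(C)(C)C)/C(O[Na])=C(\CC1(CCCC)OCCO1)C(=O)OC | intermediate
28 | 1-tert-butyl 4-methyl (2Z)-3-(tert-butoxymethyl)-2-[(2R)-2-{(1Z)-2-[(2-butyl-1,3-dioxolan-2-yl)methyl]-3-methoxy-3-oxo-1-(trifluoromethanesulfonyloxy)prop-1-en-1-yl}heptyl]but-2-enedioate | CCCCC[C@H](C/C(C(=O)OC(C)(C)C)=C(/C(=O)OC)COC(C)(C)C)/C(OS(=O)(=O)C(F)(F)F)=C(\CC1(CCCC)OCCO1)C(=O)OC | intermediate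
29 | dimethyl (2Z)-2-[(2-butyl-1,3-dioxolan-2-yl)methyl]-3-{(2R)-1-[(2Z)-1-tert-butoxy-3-(tert-butoxymethyl)-4-methoxy-1,4-dioxobut-2-en-2-yl]heptan-2-yl}but-2-enedioate | CCCCC[C@H](C/C(C(=O)OC(C)(C)C)=C(/C(=O)OC)COC(C)(C)C)/C(C(=O)OC)=C(\CC1(CCCC)OCCO1)C(=O)OC | intermediate
30 | trilithium salt of the tricarboxylic acid from 29 (ring A tert-butyl ester, tert-butyl ether and dioxolane retained; R at the stereocentre, both alkenes Z) | CCCCC[C@H](C/C(C(=O)OC(C)(C)C)=C(/C(=O)[O-])COC(C)(C)C)/C(C(=O)[O-])=C(\CC1(CCCC)OCCO1)C(=O)[O-].[Li+].[Li+].[Li+] | intermediate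
31 | 3-{(2R)-1-[4-(hydroxymethyl)-2,5-dioxo-2,5-dihydrofuran-3-yl]heptan-2-yl}-4-(2-oxohexyl)furan-2,5-dione | CCCCC[C@H](CC1=C(CO)C(=O)OC1=O)C1=C(CC(=O)CCCC)C(=O)OC1=O | target

**Step count**

Total: 17 steps. Longest linear sequence: 14 steps (steps 4 to 17, from 8 and 9); fragment 2 takes 2 steps (1–2) and the Weinreb amide 1 step (3).

**Three steps most likely to fail, with fallbacks**

Step 5 (Michael addition). The titanium enolate may convert incompletely, the acrylate may oligomerise, or the diastereomer ratio may be lower for the heptanoyl imide than hoped. The fallback sets out from 11 and comes back at 16; it sets the stereocentre by enolate alkylation instead of conjugate addition. Imide 11 is deprotonated (NaN(SiMe3)2, THF, −78 °C) to the sodium Z-enolate F1 and alkylated with allyl iodide to (4S)-4-benzyl-3-[(2R)-2-(prop-2-en-1-yl)heptanoyl]-1,3-oxazolidin-2-one F2 (same facial sense as the Michael addition). LiBH4 then gives (2R)-2-(prop-2-en-1-yl)heptan-1-ol F3, and TBSCl/imidazole gives its silyl ether F4. Hydroboration with 9-BBN gives the B-alkyl borane F5, which is oxidised in the same flask (NaOH, H2O2) to (4R)-4-{[(tert-butyldimethylsilyl)oxy]methyl}nonan-1-ol F6. TEMPO/PhI(OAc)2 in MeCN/H2O gives (4R)-4-{[(tert-butyldimethylsilyl)oxy]methyl}nonanoic acid F7, and Boc2O/DMAP/t-BuOH esterification delivers 16.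

Step 13 (aldol fragment union). The strongly basic lithium enolate may deprotonate the γ-positions of the ring A maleate in 23 (with loss of tert-butoxide) or enolise the α-branched aldehyde. The fallback sets out from 4 and 23 and comes back at 25; it replaces the preformed lithium enolate by a non-basic zinc enolate generated by metal insertion (Reformatsky reaction). Enolate 24 is brominated with CBr4 at −78 °C to methyl 2-bromo-3-(2-butyl-1,3-dioxolan-2-yl)propanoate F8. Zinc dust (activated with Me3SiCl) in THF converts it to the bromozinc ester enolate F9, which adds to 23 at 0 °C → rt to give 25.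

Step 16 (carbonylation for ring B). CO insertion at the fully substituted triflate 28, flanked by a branched carbon, may be slow, with triflate hydrolysis back to 26 or reduction competing. The fallback sets out from 28 and comes back at 30; it introduces the carboxyl carbon by reductive carboxylation with CO2 instead of CO/methanol. Treatment of 28 with CoI2(phen) (cat.), Mn powder and CO2 (1 atm) in DMA at rt, then dilute HCl, gives the maleic half-ester acid F10. LiOH under the first-stage conditions of step 17 converts F10 into the trilithium salt 30, which continues through the TFA stage to 31.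

**Further compounds**

F1 | step 5 | sodium Z-enolate of 11 | CCCCC/C=C(\O[Na])N1[C@@H](Cc2ccccc2)COC1=O
F2 | step 5 | (4S)-4-benzyl-3-[(2R)-2-(prop-2-en-1-yl)heptanoyl]-1,3-oxazolidin-2-one | CCCCC[C@H](CC=C)C(=O)N1[C@@H](Cc2ccccc2)COC1=O
F3 | step 5 | (2R)-2-(prop-2-en-1-yl)heptan-1-ol | CCCCC[C@H](CC=C)CO
F4 | step 5 | tert-butyl(dimethyl){[(2R)-2-(prop-2-en-1-yl)heptyl]oxy}silane | CCCCC[C@H](CC=C)CO[Si](C)(C)C(C)(C)C
F5 | step 5 | 9-[(4S)-4-{[(tert-butyldimethylsilyl)oxy]methyl}nonyl]-9-borabicyclo[3.3.1]nonane (same spatial arrangement as F4; the descriptor changes because boron ranks below carbon) | CCCCC[C@H](CCCB1C2CCCC1CCC2)CO[Si](C)(C)C(C)(C)C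
F6 | step 5 | (4R)-4-{[(tert-butyldimethylsilyl)oxy]methyl}nonan-1-ol | CCCCC[C@H](CCCO)CO[Si](C)(C)C(C)(C)C
F7 | step 5 | (4R)-4-{[(tert-butyldimethylsilyl)oxy]methyl}nonanoic acid | CCCCC[C@H](CCC(=O)O)CO[Si](C)(C)C(C)(C)C
F8 | step 13 | methyl 2-bromo-3-(2-butyl-1,3-dioxolan-2-yl)propanoate | CCCCC1(CC(Br)C(=O)OC)OCCO1
F9 | step 13 | bromozinc enolate of methyl 3-(2-butyl-1,3-dioxolan-2-yl)propanoate (Reformatsky reagent) | CCCCC1(CC([Zn]Br)C(=O)OC)OCCO1
F10 | step 16 | (2Z)-3-[(2-butyl-1,3-dioxolan-2-yl)methyl]-2-{(2R)-1-[(2Z)-1-tert-butoxy-3-(tert-butoxymethyl)-4-methoxy-1,4-dioxobut-2-en-2-yl]heptan-2-yl}-4-methoxy-4-oxobut-2-enoic acid | CCCCC[C@H](C/C(C(=O)OC(C)(C)C)=C(/C(=O)OC)COC(C)(C)C)/C(C(=O)O)=C(\CC1(CCCC)OCCO1)C(=O)OC
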